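**Plan**
- Retrosynthesis: the two O‑benzyl bonds are cut last. The A ring is then opened at C4a–C5 (electrocyclic bond) and C8–C8a (carbonyl addition), leaving dimethyl squarate and a 2‑aryl‑3‑benzyloxy‑4‑pyranone. That pyranone is cut at C2–C3 and O1–C8a to furan and the B‑ring aldehyde.
- Enabling feature: A‑ring carbons C5, C6, C7 and C8 all carry oxygen, with O5 and O8 para. These four carbons map onto the four carbons of a squarate‑derived 2,3,4‑trialkoxycyclobutenone, and the fusion bond C4a=C8a is the C5=C6 bond of the γ‑pyranone C ring.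
- Forward order: B ring purchased; C ring from furan (furyllithium addition, Achmatowicz expansion, epoxidation, acid aromatisation); A ring last (squarate addition, then thermal ring expansion).
- The squarate carbinol is capped as its methyl ether, so the annulation delivers 8‑OMe and the chelated 5‑OH directly.
- Stereochemistry: the target has no stereogenic element; all sp3 centres of intermediates are racemic or mixed and are erased in steps 6 and 9.

Key step: step 9

Remark: because the target is achiral, "single enantiomer" reduces to the constitution shown; no asymmetric step is needed.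

**Step 1**
Reactants: 1 3‑hydroxy‑4,5‑dimethoxybenzaldehyde
Product: 2 3‑(benzyloxy)‑4,5‑dimethoxybenzaldehyde
Conditions: BnBr, K2CO3, DMF, rt
Reagents that add atoms: benzyl bromide, BrCc1ccccc1
Why: Williamson ether synthesis on the only acidic OH masks the B‑ring phenol as a benzyl ether that tolerates organolithiums and is removed in the last step.

**Step 2**
Reactants: 2 3‑(benzyloxy)‑4,5‑dimethoxybenzaldehyde; 3 furan
Product: 5 [3‑(benzyloxy)‑4,5‑dimethoxyphenyl](furan‑2‑yl)methanol (racemic), via 2‑furyllithium 4 (not isolated)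
Conditions: furan, n‑BuLi, THF, 0 °C; then 2, −78 → 0 °C; H2O
Reagents that add atoms: none
Why: α‑Lithiation of furan followed by 1,2‑addition of the organolithium to the aldehyde forms the future C2–C3 bond, the carbinol centre arising as a racemate that is erased in step 6.

**Step 3**
Reactants: 5 [3‑(benzyloxy)‑4,5‑dimethoxyphenyl](furan‑2‑yl)methanol
Product: 6 2‑[3‑(benzyloxy)‑4,5‑dimethoxyphenyl]‑6‑hydroxy‑2H‑pyran‑3(6H)‑one (racemic; anomer mixture)
Conditions: mCPBA, CH2Cl2, 0 °C → rt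
Reagents that add atoms: 3‑chloroperbenzoic acid, OOC(=O)c1cccc(Cl)c1
Why: Achmatowicz oxidative ring expansion, in which the peracid attacks the electron‑rich furan rather than the alkoxyarene (no ring halogenation as a bromine oxidant might cause) and the carbinol oxygen closes the ene‑dione to the pyranone lactol, whose two sp3 centres may form as any mixture.

**Step 4**
Reactants: 6 2‑[3‑(benzyloxy)‑4,5‑dimethoxyphenyl]‑6‑hydroxy‑2H‑pyran‑3(6H)‑one
Product: 7 2‑[3‑(benzyloxy)‑4,5‑dimethoxyphenyl]‑6‑methoxy‑2H‑pyran‑3(6H)‑one (racemic; anomer mixture)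
Conditions: HC(OMe)3, BF3·OEt2 (cat.), CH2Cl2, 0 °C
Reagents that add atoms: trimethyl orthoformate, COC(OC)OC
Why: Lewis acid‑promoted acetal exchange (O‑glycosidation through the ring oxocarbenium ion) locks the lactol as its methyl acetal so that it cannot ring‑open under the basic epoxidation, the anomeric configuration being unimportant.

**Step 5**
Reactants: 7 2‑[3‑(benzyloxy)‑4,5‑dimethoxyphenyl]‑6‑methoxy‑2H‑pyran‑3(6H)‑one
Product: 8 4‑[3‑(benzyloxy)‑4,5‑dimethoxyphenyl]‑2‑methoxy‑3,7‑dioxabicyclo[4.1.0]heptan‑5‑one (racemic; diastereomer mixture)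
Conditions: 30% aq H2O2, NaOH (cat.), MeOH, 0 °C
Reagents that add atoms: hydrogen peroxide, OO
Why: Weitz–Scheffer nucleophilic epoxidation of the enone brings in the oxygen that becomes the pyranone C4 carbonyl and so raises the ring to the γ‑pyrone oxidation level, any epoxide diastereomer serving equally.

**Step 6**
Reactants: 8 4‑[3‑(benzyloxy)‑4,5‑dimethoxyphenyl]‑2‑methoxy‑3,7‑dioxabicyclo[4.1.0]heptan‑5‑one
Product: 9 2‑[3‑(benzyloxy)‑4,5‑dimethoxyphenyl]‑3‑hydroxy‑4H‑pyran‑4‑one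
Conditions: H2SO4 (cat.), aq dioxane, 90 °C
Reagents that add atoms: none
Why: Acid‑mediated isomerisation of the α,β‑epoxy ketone to the diosphenol, elimination of methanol from the acetal and enolisation towards the benzylic C2–H (the classical maltol synthesis) should give the aromatic 3‑hydroxy‑γ‑pyranone and remove every sp3 centre.

**Step 7**
Reactants: 9 2‑[3‑(benzyloxy)‑4,5‑dimethoxyphenyl]‑3‑hydroxy‑4H‑pyran‑4‑one
Product: 10 3‑(benzyloxy)‑2‑[3‑(benzyloxy)‑4,5‑dimethoxyphenyl]‑4H‑pyran‑4‑one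
Conditions: BnBr, K2CO3, DMF, 50 °C
Reagents that add atoms: benzyl bromide, BrCc1ccccc1
Why: Williamson O‑benzylation of the acidic enolic 3‑OH, as in the preparation of benzyl maltol, removes the only acidic proton before the metalation.

**Step 8**
Reactants: 10 3‑(benzyloxy)‑2‑[3‑(benzyloxy)‑4,5‑dimethoxyphenyl]‑4H‑pyran‑4‑one; 11 dimethyl squarate
Product: 14 4‑{5‑(benzyloxy)‑6‑[3‑(benzyloxy)‑4,5‑dimethoxyphenyl]‑4‑oxo‑4H‑pyran‑2‑yl}‑2,3,4‑trimethoxycyclobut‑2‑en‑1‑one (racemic), via 6‑lithiopyranone 12 (not isolated), via lithium alkoxide 13 (not isolated)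
Conditions: LiTMP (TMP, n‑BuLi), THF, −78 °C; cannulate into 11, THF, −78 °C; then MeOTf, −78 → 0 °C
Reagents that add atoms: methyl trifluoromethanesulfonate, COS(=O)(=O)C(F)(F)F
Why: Kinetic deprotonation with the hindered, non‑nucleophilic amide should occur at C6–H, the sp2 C–H next to the ring oxygen (directed metalation as in the C2‑lithiation of 3‑substituted chromones), the vinyllithium then adds 1,2 to one squarate carbonyl and the tertiary lithium alkoxide is O‑methylated in situ, the new quaternary centre being racemic and destroyed in step 9.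

**Step 9**
Reactants: 14 4‑{5‑(benzyloxy)‑6‑[3‑(benzyloxy)‑4,5‑dimethoxyphenyl]‑4‑oxo‑4H‑pyran‑2‑yl}‑2,3,4‑trimethoxycyclobut‑2‑en‑1‑one
Product: 17 3‑(benzyloxy)‑2‑[3‑(benzyloxy)‑4,5‑dimethoxyphenyl]‑5‑hydroxy‑6,7,8‑trimethoxy‑4H‑chromen‑4‑one, via dienylketene 15 (not isolated), via 4aH‑dienone 16 (not isolated)
Conditions: degassed p‑xylene, 138 °C, Ar
Reagents that add atoms: none
Why: Heating should open the cyclobutenone by a conrotatory 4π electrocyclic reaction to the (Z)‑dienylketene 15, the donor 4‑methoxy group turning outward so that the pyranonyl arm lies beside the ketene; a thermal disrotatory 6π electrocyclisation then joins the ketene carbon to pyranone C5 (flavone C4a–C5), closing the six‑membered carbocyclic A ring as dienone 16, and enolisation of the doubly activated C4a–H gives the phenol. The closest known reaction type is the Moore rearrangement of 4‑alkenyl‑ and 4‑heteroaryl‑4‑hydroxy(alkoxy)cyclobutenones to hydroquinones and their monoethers, applied here to a pyranonyl substituent. No stereocentre survives, since the carbinol carbon of 14 and C4a of 16 both become sp2. The step needs outward rotation of OMe, which the electronic preference of donor substituents provides, and because no free OH is present to lactonise a wrongly rotated ketene, that isomer can only re‑close and re‑open. It also needs a single site of closure, which is secured because the pyranone carbon bearing the four‑membered ring has only one carbon neighbour in its ring (C5), the other being O1. The ketene carbon ends as the chelated 5‑OH, the carbinol carbon as C8–OMe and the squarate methoxyls as 6‑ and 7‑OMe, so no selective methylation and no air‑sensitive hydroquinone are involved.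

**Step 10**
Reactants: 17 3‑(benzyloxy)‑2‑[3‑(benzyloxy)‑4,5‑dimethoxyphenyl]‑5‑hydroxy‑6,7,8‑trimethoxy‑4H‑chromen‑4‑one
Product: 18 3‑demethyldigicitrin (3,5‑dihydroxy‑2‑(3‑hydroxy‑4,5‑dimethoxyphenyl)‑6,7,8‑trimethoxy‑4H‑chromen‑4‑one)
Conditions: H2 (1 atm), 10% Pd/C, EtOAc–MeOH, rt
Reagents that add atoms: none
Why: Palladium‑catalysed hydrogenolysis should cleave both benzyl ethers while the tetrasubstituted flavonol double bond, the chelated carbonyl and the methyl ethers stay untouched under one atmosphere of hydrogen.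

**Compound list**
1 | 3‑hydroxy‑4,5‑dimethoxybenzaldehyde | COc1cc(C=O)cc(O)c1OC | starting material
2 | 3‑(benzyloxy)‑4,5‑dimethoxybenzaldehyde | COc1cc(C=O)cc(OCc2ccccc2)c1OC | intermediate
3 | furan | c1ccoc1 | starting material
4 | 2‑furyllithium | [Li]c1ccco1 | intermediate (not isolated)
5 | [3‑(benzyloxy)‑4,5‑dimethoxyphenyl](furan‑2‑yl)methanol (racemic) | COc1cc(C(O)c2ccco2)cc(OCc2ccccc2)c1OC | intermediate
6 | 2‑[3‑(benzyloxy)‑4,5‑dimethoxyphenyl]‑6‑hydroxy‑2H‑pyran‑3(6H)‑one (racemic, anomer mixture) | COc1cc(C2OC(O)C=CC2=O)cc(OCc2ccccc2)c1OC | intermediate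
7 | 2‑[3‑(benzyloxy)‑4,5‑dimethoxyphenyl]‑6‑methoxy‑2H‑pyran‑3(6H)‑one (racemic, anomer mixture) | COc1cc(C2OC(OC)C=CC2=O)cc(OCc2ccccc2)c1OC | intermediate
8 | 4‑[3‑(benzyloxy)‑4,5‑dimethoxyphenyl]‑2‑methoxy‑3,7‑dioxabicyclo[4.1.0]heptan‑5‑one (racemic, diastereomer mixture) | COc1cc(C2OC(OC)C3OC3C2=O)cc(OCc2ccccc2)c1OC | intermediate
9 | 2‑[3‑(benzyloxy)‑4,5‑dimethoxyphenyl]‑3‑hydroxy‑4H‑pyran‑4‑one | COc1cc(-c2occc(=O)c2O)cc(OCc2ccccc2)c1OC | intermediate
10 | 3‑(benzyloxy)‑2‑[3‑(benzyloxy)‑4,5‑dimethoxyphenyl]‑4H‑pyran‑4‑one | COc1cc(-c2occc(=O)c2OCc2ccccc2)cc(OCc2ccccc2)c1OC | intermediate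
11 | dimethyl squarate (3,4‑dimethoxycyclobut‑3‑ene‑1,2‑dione) | COC1=C(OC)C(=O)C1=O | starting material
12 | 3‑(benzyloxy)‑2‑[3‑(benzyloxy)‑4,5‑dimethoxyphenyl]‑6‑lithio‑4H‑pyran‑4‑one | COc1cc(-c2oc([Li])cc(=O)c2OCc2ccccc2)cc(OCc2ccccc2)c1OC | intermediate (not isolated)
13 | lithium 1‑{5‑(benzyloxy)‑6‑[3‑(benzyloxy)‑4,5‑dimethoxyphenyl]‑4‑oxo‑4H‑pyran‑2‑yl}‑2,3‑dimethoxy‑4‑oxocyclobut‑2‑en‑1‑olate (racemic) | COC1=C(OC)C(O[Li])(c2cc(=O)c(OCc3ccccc3)c(-c3cc(OC)c(OC)c(OCc4ccccc4)c3)o2)C1=O | intermediate (not isolated)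
14 | 4‑{5‑(benzyloxy)‑6‑[3‑(benzyloxy)‑4,5‑dimethoxyphenyl]‑4‑oxo‑4H‑pyran‑2‑yl}‑2,3,4‑trimethoxycyclobut‑2‑en‑1‑one (racemic) | COC1=C(OC)C(OC)(c2cc(=O)c(OCc3ccccc3)c(-c3cc(OC)c(OC)c(OCc4ccccc4)c3)o2)C1=O | intermediate
15 | (3Z)‑4‑{5‑(benzyloxy)‑6‑[3‑(benzyloxy)‑4,5‑dimethoxyphenyl]‑4‑oxo‑4H‑pyran‑2‑yl}‑2,3,4‑trimethoxybuta‑1,3‑dien‑1‑one | O=C=C(OC)/C(OC)=C(/OC)c1cc(=O)c(OCc2ccccc2)c(-c2cc(OC)c(OC)c(OCc3ccccc3)c2)o1 | intermediate (not isolated)
16 | 3‑(benzyloxy)‑2‑[3‑(benzyloxy)‑4,5‑dimethoxyphenyl]‑6,7,8‑trimethoxy‑4aH‑chromene‑4,5‑dione (racemic) | COC1=C(OC)C(=O)C2C(=O)C(OCc3ccccc3)=C(c3cc(OC)c(OC)c(OCc4ccccc4)c3)OC2=C1OC | intermediate (not isolated)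
17 | 3‑(benzyloxy)‑2‑[3‑(benzyloxy)‑4,5‑dimethoxyphenyl]‑5‑hydroxy‑6,7,8‑trimethoxy‑4H‑chromen‑4‑one | COc1cc(-c2oc3c(OC)c(OC)c(OC)c(O)c3c(=O)c2OCc2ccccc2)cc(OCc2ccccc2)c1OC | intermediate
18 | 3‑demethyldigicitrin | COc1cc(-c2oc3c(OC)c(OC)c(OC)c(O)c3c(=O)c2O)cc(O)c1OC | target

**Totals**
Total step count: 10. Longest linear sequence: 10 steps (1 → 18); furan and dimethyl squarate enter as purchased materials.

**Steps most likely to fail**

Step 8. Deprotonation could stray to the O‑benzylic methylene or to C5 (with ring fragmentation). The C6‑lithio species could add to unmetalated 10, and methyl triflate could alkylate the pyranone carbonyl oxygen. Fallback: setting out from 10, zincation with TMPZnCl·LiCl in THF at 25 °C and iodolysis would give 3‑(benzyloxy)‑2‑[3‑(benzyloxy)‑4,5‑dimethoxyphenyl]‑6‑iodo‑4H‑pyran‑4‑one F1. Iodine–magnesium exchange with i‑PrMgCl·LiCl at −40 °C, addition of the Grignard reagent to 11 and aqueous quench would give the free carbinol 4‑{5‑(benzyloxy)‑6‑[3‑(benzyloxy)‑4,5‑dimethoxyphenyl]‑4‑oxo‑4H‑pyran‑2‑yl}‑4‑hydroxy‑2,3‑dimethoxycyclobut‑2‑en‑1‑one F2. Purdie methylation of F2 (MeI, Ag2O, MeCN) comes back to the route at 14.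

Step 9. The 4π opening is reversible and the 6π closure must engage C5 of a push–pull (vinylogous ester) double bond. If that closure is slow, ketene oligomerisation or thermal erosion of the benzyl enol ether would take over. Fallback: setting out from 2, Claisen–Schmidt condensation with purchased 1‑(2‑hydroxy‑3,4,5,6‑tetramethoxyphenyl)ethan‑1‑one F3 (KOH, EtOH) would give (E)‑3‑[3‑(benzyloxy)‑4,5‑dimethoxyphenyl]‑1‑(2‑hydroxy‑3,4,5,6‑tetramethoxyphenyl)prop‑2‑en‑1‑one F4. Iodine‑catalysed oxidative cyclisation in DMSO at 120 °C would give 2‑[3‑(benzyloxy)‑4,5‑dimethoxyphenyl]‑5,6,7,8‑tetramethoxy‑4H‑chromen‑4‑one F5. Epoxidation of C2=C3 with dimethyldioxirane and acid‑induced opening would give 2‑[3‑(benzyloxy)‑4,5‑dimethoxyphenyl]‑3‑hydroxy‑5,6,7,8‑tetramethoxy‑4H‑chromen‑4‑one F6. BCl3 (CH2Cl2, −78 → 0 °C) should then remove the chelated 5‑O‑methyl group and the benzyl ether and come back to the route at 18.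

Step 6. The acid may cleave the aryl benzyl ether, or the epoxy ketone may divert to ring‑contracted furyl ketones instead of eliminating methanol. Loss of the benzyl group alone would be repaired in step 7, which would re‑benzylate both hydroxyls. Fallback: setting out from 2, a Lewis acid‑mediated hetero‑Diels–Alder reaction with trans‑1‑methoxy‑3‑(trimethylsilyloxy)buta‑1,3‑diene (BF3·OEt2, CH2Cl2, −78 °C; then TFA) would give 2‑[3‑(benzyloxy)‑4,5‑dimethoxyphenyl]‑2,3‑dihydro‑4H‑pyran‑4‑one F7. Enolate hydroxylation (LiHMDS, THF, −78 °C; then 2‑(phenylsulfonyl)‑3‑phenyloxaziridine) would give 2‑[3‑(benzyloxy)‑4,5‑dimethoxyphenyl]‑3‑hydroxy‑2,3‑dihydro‑4H‑pyran‑4‑one F8. Dess–Martin oxidation to the 3,4‑dione, which enolises at once to the aromatic pyranone, comes back to the route at 9.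

**Further compounds**
F1 | step 8 | 3‑(benzyloxy)‑2‑[3‑(benzyloxy)‑4,5‑dimethoxyphenyl]‑6‑iodo‑4H‑pyran‑4‑one | COc1cc(-c2oc(I)cc(=O)c2OCc2ccccc2)cc(OCc2ccccc2)c1OC
F2 | step 8 | 4‑{5‑(benzyloxy)‑6‑[3‑(benzyloxy)‑4,5‑dimethoxyphenyl]‑4‑oxo‑4H‑pyran‑2‑yl}‑4‑hydroxy‑2,3‑dimethoxycyclobut‑2‑en‑1‑one (racemic) | COC1=C(OC)C(O)(c2cc(=O)c(OCc3ccccc3)c(-c3cc(OC)c(OC)c(OCc4ccccc4)c3)o2)C1=O
F3 | step 9 | 1‑(2‑hydroxy‑3,4,5,6‑tetramethoxyphenyl)ethan‑1‑one | CC(=O)c1c(O)c(OC)c(OC)c(OC)c1OC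
F4 | step 9 | (E)‑3‑[3‑(benzyloxy)‑4,5‑dimethoxyphenyl]‑1‑(2‑hydroxy‑3,4,5,6‑tetramethoxyphenyl)prop‑2‑en‑1‑one | COc1cc(/C=C/C(=O)c2c(O)c(OC)c(OC)c(OC)c2OC)cc(OCc2ccccc2)c1OC
F5 | step 9 | 2‑[3‑(benzyloxy)‑4,5‑dimethoxyphenyl]‑5,6,7,8‑tetramethoxy‑4H‑chromen‑4‑one | COc1cc(-c2cc(=O)c3c(OC)c(OC)c(OC)c(OC)c3o2)cc(OCc2ccccc2)c1OC
F6 | step 9 | 2‑[3‑(benzyloxy)‑4,5‑dimethoxyphenyl]‑3‑hydroxy‑5,6,7,8‑tetramethoxy‑4H‑chromen‑4‑one | COc1cc(-c2oc3c(OC)c(OC)c(OC)c(OC)c3c(=O)c2O)cc(OCc2ccccc2)c1OC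
F7 | step 6 | 2‑[3‑(benzyloxy)‑4,5‑dimethoxyphenyl]‑2,3‑dihydro‑4H‑pyran‑4‑one (racemic) | COc1cc(C2CC(=O)C=CO2)cc(OCc2ccccc2)c1OC
F8 | step 6 | 2‑[3‑(benzyloxy)‑4,5‑dimethoxyphenyl]‑3‑hydroxy‑2,3‑dihydro‑4H‑pyran‑4‑one (racemic) | COc1cc(C2OC=CC(=O)C2O)cc(OCc2ccccc2)c1OC
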